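**Retrosynthetic overview**

- The strategy rests on the trisubstituted C=C of the central cyclohexene. Its fully substituted carbon carries C3 of quinolinone ring A, and its CH carbon is bonded to the quaternary C(CH3)–O carbon of the bridging ether. This is the 3-aryl-cyclohex-2-enyl pattern left when an aryl–metal adds across an alkyne and then to a tethered methyl ketone.
- Last disconnections: the O–C(CH3)2 bond (ring-A 4-OH onto the isopropenyl group, dihydropyran ring), then the O–C(CH3) bond (ring-B 4-OH onto the cyclohexenyl cation, bridging ether ring).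
- Key disconnection: the aryl–C(alkene) and C(alkene)–C(OH)(CH3) bonds, made together by nickel-catalysed anti-arylative cyclisation of a silyl alkynyl methyl ketone with the ring-A boronic acid (closes the cyclohexene).
- The alkynyl ketone comes from catalytic Michael addition of the hydroxyquinolinone to an (R)-enone. The enone comes from (S)-limonene by ring opening of isopiperitenone oxide, which puts the alkyne directly on the stereocentre; a one-carbon alkynylation of the limonene keto-aldehyde would leave one CH2 too many.
- Ring order: two quinolinone bicycles (from 2,3-dimethoxyaniline and diethyl malonate), then cyclohexene, then bridging ether ring, then dihydropyran.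

Key step: step 14

Remark: the carbinol centre of 5, the epoxide centres of 2 and 7 and the carbinol centre of 26 are destroyed later and are carried as mixtures; the facial sense of the amine catalyst in step 12 is assigned by analogy with asymmetric aza-warfarin additions, and the quinine-derived pseudoenantiomer is taken instead if the analogy does not hold.

**Route**

Step 1
Reactants: 1 (S)-limonene
Product: 2 (4S)-limonene 1,2-oxide (cis/trans mixture)
Conditions: mCPBA (1.0 equiv), NaHCO3, CH2Cl2, 0 °C
Reagents that add atoms: 3-chloroperoxybenzoic acid, OOC(=O)c1cccc(Cl)c1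
Why: Prilezhaev epoxidation should take the electron-richer trisubstituted ring alkene in preference to the 1,1-disubstituted isopropenyl group; the two epoxide centres form as a mixture, which is acceptable because both are destroyed by step 5.

Step 2
Reactants: 2 (4S)-limonene 1,2-oxide
Product: 5 (4S)-1-methyl-4-(prop-1-en-2-yl)cyclohex-2-en-1-ol, via hydroxy selenide 3 (not isolated), via selenoxide 4 (not isolated)
Conditions: (PhSe)2, NaBH4, EtOH, reflux; then 30% H2O2, pyridine, THF, 0 °C to rt
Reagents that add atoms: none
Why: Epoxide-to-allylic-alcohol transposition by selenide opening and selenoxide syn-elimination: benzeneselenolate should open the trans-oxide at the secondary carbon C2 in a trans-diaxial SN2 sense, and the selenoxide can eliminate only towards C3 because C1 has no hydrogen, so the C2=C3 alkene and the tertiary carbinol result with C4 untouched (the sluggish cis-oxide is removed here).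

Step 3
Reactants: 5 (4S)-1-methyl-4-(prop-1-en-2-yl)cyclohex-2-en-1-ol
Product: 6 (6R)-3-methyl-6-(prop-1-en-2-yl)cyclohex-2-en-1-one ((R)-isopiperitenone)
Conditions: pyridinium chlorochromate [C5H5NH][CrO3Cl], 4 Å MS, CH2Cl2, rt
Reagents that add atoms: pyridinium chlorochromate, [O-][Cr](=O)(=O)Cl.c1cc[nH+]cc1 (the carbonyl oxygen, through the [3,3] shift)
Why: Babler–Dauben oxidative transposition: the chromate ester of the tertiary allylic alcohol should shift to C3 and be oxidised there, giving the 3-methyl enone with its carbonyl next to the stereocentre; both carbinol epimers converge and no stereocentre is formed.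

Step 4
Reactants: 6 (R)-isopiperitenone
Product: 7 (3R)-6-methyl-3-(prop-1-en-2-yl)-7-oxabicyclo[4.1.0]heptan-2-one (epoxide diastereomers)
Conditions: 30% H2O2, LiOH (0.2 equiv), MeOH, −10 to 0 °C
Reagents that add atoms: hydrogen peroxide, OO
Why: Weitz–Scheffer nucleophilic epoxidation: hydroperoxide should add to the enone β-carbon and close on the α-carbon while the electron-rich isopropenyl group stays inert; the epoxide configuration is irrelevant, and cold, substoichiometric base is chosen to spare the enolisable carbon that bears the isopropenyl group.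

Step 5
Reactants: 7 isopiperitenone oxide
Product: 9 (5R)-5-ethynyl-6-methylhept-6-en-2-one, via epoxy tosylhydrazone 8 (not isolated)
Conditions: TsNHNH2, AcOH/CH2Cl2 (1:1), −20 °C to rt
Reagents that add atoms: none
Why: Eschenmoser–Tanabe fragmentation: the epoxy tosylhydrazone should open to the hydroxy azoalkene and fragment with loss of N2 and sulfinate, so that the former carbonyl carbon and its α-carbon become a terminal alkyne directly on the stereocentre and the β-carbon becomes the methyl ketone, with the stereocentre untouched.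

Step 6
Reactants: 9 (5R)-5-ethynyl-6-methylhept-6-en-2-one
Product: 11 (5R)-6-methyl-5-[(trimethylsilyl)ethynyl]hept-6-en-2-one, via bis-silyl enol ether 10 (not isolated)
Conditions: LiN(i-Pr)2 (2.2 equiv), THF, −78 °C; Me3SiCl (2.5 equiv); then 0.5 M HCl, 0 °C
Reagents that add atoms: chlorotrimethylsilane, C[Si](C)(C)Cl
Why: Enolate and acetylide are formed together and both silylated, and the labile enol silyl ether should hydrolyse on mild acid work-up while the alkynyl C–Si bond survives (C-silylation of a terminal alkyne); the stereocentre is not deprotonated at −78 °C.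

Step 7
Reactants: 11 (5R)-6-methyl-5-[(trimethylsilyl)ethynyl]hept-6-en-2-one
Product: 13 (3E,5R)-6-methyl-5-[(trimethylsilyl)ethynyl]hepta-3,6-dien-2-one, via internal silyl enol ether 12 (not isolated)
Conditions: Me3SiI, (Me3Si)2NH, CH2Cl2, −20 °C to rt; then Pd(OAc)2 (1.0 equiv), MeCN, rt
Reagents that add atoms: none
Why: Saegusa–Ito oxidation: the thermodynamic internal trimethylsilyl enol ether should give the palladium enolate with Pd(OAc)2 (divalent palladium), and β-hydride elimination gives the (E)-enone; the minor terminal enol ether has no β-hydrogen and only returns ketone 11.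

Step 8
Reactants: 14 2,3-dimethoxyaniline
Product: 16 2,3-dimethoxy-N-methylaniline, via N-methoxymethyl aniline 15 (not isolated)
Conditions: (CH2O)n, NaOMe, MeOH, reflux; then NaBH4, reflux
Reagents that add atoms: formaldehyde (as paraformaldehyde), C=O
Why: Mono-N-methylation by reductive amination: aniline and formaldehyde should give the N-(methoxymethyl)aniline in methoxide/methanol, which NaBH4 reduces to the N-methylaniline without over-alkylation.

Step 9
Reactants: 16 2,3-dimethoxy-N-methylaniline; 17 diethyl malonate
Product: 19 4-hydroxy-7,8-dimethoxy-1-methylquinolin-2(1H)-one, via malonanilic ester 18 (not isolated)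
Conditions: Ph2O, 250 °C, EtOH distilled off
Reagents that add atoms: none
Why: Thermal malonate condensation: aminolysis of one ester gives the malonanilic ester, which should cyclise by intramolecular acylation at the only free ortho position of the electron-rich ring to the 4-hydroxyquinolin-2-one.

Step 10
Reactants: 19 4-hydroxy-7,8-dimethoxy-1-methylquinolin-2(1H)-one
Product: 20 7,8-dimethoxy-4-(methoxymethoxy)-1-methylquinolin-2(1H)-one
Conditions: MOMCl, i-Pr2NEt, CH2Cl2, 0 °C to rt
Reagents that add atoms: chloromethyl methyl ether, COCCl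
Why: O-Alkylation of the acidic 4-hydroxyl (a vinylogous carboxylic acid) by the hard electrophile MOMCl should give the 4-MOM ether, which also directs the metalation of step 11.

Step 11
Reactants: 20 7,8-dimethoxy-4-(methoxymethoxy)-1-methylquinolin-2(1H)-one
Product: 23 [7,8-dimethoxy-4-(methoxymethoxy)-1-methyl-2-oxo-1,2-dihydroquinolin-3-yl]boronic acid, via 3-lithioquinolinone 21 (not isolated), via lithium triisopropoxyborate 22 (not isolated)
Conditions: n-BuLi, THF, −78 °C; B(Oi-Pr)3, −78 to 0 °C; aq. NH4Cl
Reagents that add atoms: triisopropyl borate, CC(C)OB(OC(C)C)OC(C)C; water, O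
Why: Directed metalation then borylation: C3–H, flanked by the lactam carbonyl and the 4-MOM-oxy group, should be lithiated selectively, and the aryllithium is trapped as the borate and hydrolysed at near-neutral pH so that the MOM group survives.

Step 12
Reactants: 13 (3E,5R)-6-methyl-5-[(trimethylsilyl)ethynyl]hepta-3,6-dien-2-one; 19 4-hydroxy-7,8-dimethoxy-1-methylquinolin-2(1H)-one
Product: 24 4-hydroxy-7,8-dimethoxy-1-methyl-3-[(4R,5R)-6-methyl-2-oxo-5-[(trimethylsilyl)ethynyl]hept-6-en-4-yl]quinolin-2(1H)-one (in equilibrium with its cyclic hemiketals)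
Conditions: 9-amino-9-deoxy-epi-quinidine (20 mol%), CF3CO2H (40 mol%), CH2Cl2, 0 °C to rt
Reagents that add atoms: none
Why: Iminium-catalysed Michael addition: the primary amine salt activates the (E)-enone as its iminium ion and C3 of the hydroxyquinolinone should add to the β-carbon on the face selected by the catalyst, setting the new (R) centre under catalyst control, while the acidic medium and low temperature limit dienamine formation at the existing γ-centre.

Step 13
Reactants: 24 Michael adduct
Product: 25 7,8-dimethoxy-4-(methoxymethoxy)-1-methyl-3-[(4R,5R)-6-methyl-2-oxo-5-[(trimethylsilyl)ethynyl]hept-6-en-4-yl]quinolin-2(1H)-one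
Conditions: MOMCl, i-Pr2NEt, CH2Cl2, 0 °C to rt
Reagents that add atoms: chloromethyl methyl ether, COCCl
Why: Base should convert the hemiketal/enol mixture into the open-chain 4-oxido anion, which is O-alkylated by MOMCl; this frees the methyl ketone and masks the acidic hydroxyl before the nickel step.

Step 14
Reactants: 25 silyl alkynyl methyl ketone; 23 ring-A boronic acid (2.0 equiv)
Product: 26 (4R,5R)-3,5-bis[7,8-dimethoxy-4-(methoxymethoxy)-1-methyl-2-oxo-1,2-dihydroquinolin-3-yl]-1-methyl-4-(prop-1-en-2-yl)-2-(trimethylsilyl)cyclohex-2-en-1-ol (both C1 epimers)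
Conditions: Ni(OAc)2·4H2O (10 mol%), (S)-t-Bu-PHOX (10 mol%), CF3CH2OH, 80 °C
Reagents that add atoms: none
Why: Transmetallation of 23 to the divalent nickel acetate or alkoxide gives an aryl–nickel species that should add syn across the silyl alkyne with the aryl group on the carbon remote from silicon, nickel ending alpha to silicon. The alpha-silyl alkenylnickel then isomerises reversibly so that nickel comes cis to the chain, and only this isomer can reach the methyl ketone; 1,2-addition closes the cyclohexene by a 6-exo-trig attack on the carbonyl with the new C=C endocyclic, and protonolysis of the nickel alkoxide by the solvent turns the catalyst over. The closest known reaction type is the nickel/phosphinooxazoline-catalysed anti-carbometallative arylative cyclisation of alkynyl ketones with arylboronic acids to 3-arylcyclohex-2-enols. The one new stereocentre, the carbinol carbon, is not controlled (the ligand's chirality is not relied on) and need not be, because it is ionised in step 15; the two existing centres are not enolisable and stay untouched. The step needs aryl delivery beta to silicon and anti addition: the silyl group secures the first, and the second is enforced because ring closure is possible only from the isomerised alkenylnickel. The demanding element is the doubly ortho-substituted heteroarylboronic acid, used in excess against protodeboronation.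

Step 15
Reactants: 26 3-aryl-2-silylcyclohex-2-enol
Product: 29 bridged ether with free ring-A hydroxyl, isopropenyl group and no silicon, via MOM-free triol 27 (not isolated), via silylated bridged ether 28 (not isolated)
Conditions: CF3CO2H/CH2Cl2/H2O (20:80:1), 0 °C to rt
Reagents that add atoms: none
Why: Acid should hydrolyse both acetal-type MOM ethers and ionise the tertiary allylic alcohol (SN1) to the cyclohexenyl cation, which the ring-B 4-hydroxyl captures at the methyl-bearing terminus to close the bridging ether ring and set the quaternary centre (only the arrangement cis to aryl B can bridge; the ring-A hydroxyl cannot reach the cation because it is trans across the ring alkene), and ipso-protonation of the aryl-conjugated vinylsilane removes silicon (protodesilylation).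

Step 16
Reactants: 29 bridged ether with free ring-A hydroxyl
Product: 30 target CNP0237003.1
Conditions: CF3SO3H (10 mol%), CH2Cl2, 0 °C to rt
Reagents that add atoms: none
Why: Brønsted-acid hydroalkoxylation: Markovnikov protonation of the isopropenyl group gives the tertiary cation, which the ring-A 4-hydroxyl should capture in a six-membered closure to the gem-dimethyl dihydropyran; no stereocentre is formed or changed.

**Compound list**

1 | (S)-limonene | CC1=CC[C@H](CC1)C(C)=C | starting material
2 | (4S)-limonene 1,2-oxide, cis/trans | CC12OC1C[C@H](CC2)C(C)=C | intermediate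
3 | (4S)-1-methyl-2-(phenylselanyl)-4-(prop-1-en-2-yl)cyclohexan-1-ol | CC1(O)C([Se]c2ccccc2)C[C@H](CC1)C(C)=C | intermediate
4 | (4S)-1-methyl-2-(phenylseleninyl)-4-(prop-1-en-2-yl)cyclohexan-1-ol | CC1(O)C([Se](=O)c2ccccc2)C[C@H](CC1)C(C)=C | intermediate
5 | (4S)-1-methyl-4-(prop-1-en-2-yl)cyclohex-2-en-1-ol | CC1(O)C=C[C@H](CC1)C(C)=C | intermediate
6 | (6R)-3-methyl-6-(prop-1-en-2-yl)cyclohex-2-en-1-one | CC1=CC(=O)[C@H](CC1)C(C)=C | intermediate
7 | (3R)-6-methyl-3-(prop-1-en-2-yl)-7-oxabicyclo[4.1.0]heptan-2-one | CC12OC1C(=O)[C@H](CC2)C(C)=C | intermediate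
8 | tosylhydrazone of 7 | CC12OC1C(=NNS(=O)(=O)c3ccc(C)cc3)[C@H](CC2)C(C)=C | intermediate
9 | (5R)-5-ethynyl-6-methylhept-6-en-2-one | CC(=O)CC[C@@H](C#C)C(C)=C | intermediate
10 | trimethyl{[(5R)-6-methyl-5-[(trimethylsilyl)ethynyl]hepta-1,6-dien-2-yl]oxy}silane | C=C(O[Si](C)(C)C)CC[C@@H](C#C[Si](C)(C)C)C(C)=C | intermediate
11 | (5R)-6-methyl-5-[(trimethylsilyl)ethynyl]hept-6-en-2-one | CC(=O)CC[C@@H](C#C[Si](C)(C)C)C(C)=C | intermediate
12 | trimethyl{[(5R)-6-methyl-5-[(trimethylsilyl)ethynyl]hepta-2,6-dien-2-yl]oxy}silane | CC(O[Si](C)(C)C)=CC[C@@H](C#C[Si](C)(C)C)C(C)=C | intermediate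
13 | (3E,5R)-6-methyl-5-[(trimethylsilyl)ethynyl]hepta-3,6-dien-2-one | CC(=O)/C=C/[C@@H](C#C[Si](C)(C)C)C(C)=C | intermediate
14 | 2,3-dimethoxyaniline | COc1cccc(N)c1OC | starting material
15 | 2,3-dimethoxy-N-(methoxymethyl)aniline | COCNc1cccc(OC)c1OC | intermediate
16 | 2,3-dimethoxy-N-methylaniline | CNc1cccc(OC)c1OC | intermediate
17 | diethyl malonate | CCOC(=O)CC(=O)OCC | starting material
18 | ethyl 3-[(2,3-dimethoxyphenyl)(methyl)amino]-3-oxopropanoate | CCOC(=O)CC(=O)N(C)c1cccc(OC)c1OC | intermediate
19 | 4-hydroxy-7,8-dimethoxy-1-methylquinolin-2(1H)-one | COc1ccc2c(O)cc(=O)n(C)c2c1OC | intermediate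
20 | 7,8-dimethoxy-4-(methoxymethoxy)-1-methylquinolin-2(1H)-one | COc1ccc2c(OCOC)cc(=O)n(C)c2c1OC | intermediate
21 | 3-lithio-7,8-dimethoxy-4-(methoxymethoxy)-1-methylquinolin-2(1H)-one | COc1ccc2c(OCOC)c([Li])c(=O)n(C)c2c1OC | intermediate
22 | lithium triisopropoxy[7,8-dimethoxy-4-(methoxymethoxy)-1-methyl-2-oxoquinolin-3-yl]borate | COc1ccc2c(OCOC)c([B-](OC(C)C)(OC(C)C)OC(C)C)c(=O)n(C)c2c1OC.[Li+] | intermediate
23 | [7,8-dimethoxy-4-(methoxymethoxy)-1-methyl-2-oxo-1,2-dihydroquinolin-3-yl]boronic acid | COc1ccc2c(OCOC)c(B(O)O)c(=O)n(C)c2c1OC | intermediate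
24 | 4-hydroxy-7,8-dimethoxy-1-methyl-3-[(4R,5R)-6-methyl-2-oxo-5-[(trimethylsilyl)ethynyl]hept-6-en-4-yl]quinolin-2(1H)-one | CC(=O)C[C@@H](c1c(O)c2ccc(OC)c(OC)c2n(C)c1=O)[C@@H](C#C[Si](C)(C)C)C(C)=C | intermediate
25 | 7,8-dimethoxy-4-(methoxymethoxy)-1-methyl-3-[(4R,5R)-6-methyl-2-oxo-5-[(trimethylsilyl)ethynyl]hept-6-en-4-yl]quinolin-2(1H)-one | CC(=O)C[C@@H](c1c(OCOC)c2ccc(OC)c(OC)c2n(C)c1=O)[C@@H](C#C[Si](C)(C)C)C(C)=C | intermediate
26 | (4R,5R)-3,5-bis[7,8-dimethoxy-4-(methoxymethoxy)-1-methyl-2-oxoquinolin-3-yl]-1-methyl-4-(prop-1-en-2-yl)-2-(trimethylsilyl)cyclohex-2-en-1-ol, C1 epimers | COc1ccc2c(OCOC)c(c(=O)n(C)c2c1OC)C1=C([Si](C)(C)C)C(C)(O)C[C@@H](c3c(OCOC)c4ccc(OC)c(OC)c4n(C)c3=O)[C@@H]1C(C)=C | intermediate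
27 | (4R,5R)-3,5-bis(4-hydroxy-7,8-dimethoxy-1-methyl-2-oxoquinolin-3-yl)-1-methyl-4-(prop-1-en-2-yl)-2-(trimethylsilyl)cyclohex-2-en-1-ol | COc1ccc2c(O)c(c(=O)n(C)c2c1OC)C1=C([Si](C)(C)C)C(C)(O)C[C@@H](c3c(O)c4ccc(OC)c(OC)c4n(C)c3=O)[C@@H]1C(C)=C | intermediate
28 | bridged ether (ring-B O4 to the methyl-bearing carbon, S at that carbon) with trimethylsilyl on the ring alkene, ring-A 4-hydroxyl free, isopropenyl intact | COc1ccc2c(O)c(c(=O)n(C)c2c1OC)C1=C([Si](C)(C)C)[C@]2(C)C[C@@H](c3c(c4ccc(OC)c(OC)c4n(C)c3=O)O2)[C@@H]1C(C)=C | intermediate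
29 | bridged ether as 28 without silicon (ring alkene CH) | COc1ccc2c(O)c(c(=O)n(C)c2c1OC)C1=C[C@]2(C)C[C@@H](c3c(c4ccc(OC)c(OC)c4n(C)c3=O)O2)[C@@H]1C(C)=C | intermediate
30 | CNP0237003.1 | COc1ccc2c3c(c(=O)n(C)c2c1OC)C1=C[C@]2(C)C[C@@H](c4c(c5ccc(OC)c(OC)c5n(C)c4=O)O2)[C@@H]1C(C)(C)O3 | target

**Step count**

Total: 16 steps. Longest linear sequence: 12 steps (steps 1–7 and 12–16).

**Steps most likely to fail**

1. Step 14. Protodeboronation of the doubly ortho-substituted boronic acid may outrun transmetallation, insertion next to the branched propargylic carbon may be slow, or the alkenylnickel may be protonated before it isomerises and closes (open-chain hydroarylation); hot trifluoroethanol may also strip a MOM group. The fallback uses an aryl iodide, a syn addition and a separate ring closure; it sets out from 20 and 25 and comes back at 29. Lithiation of 20 as in step 11 and an I2 quench give 3-iodo-7,8-dimethoxy-4-(methoxymethoxy)-1-methylquinolin-2(1H)-one F1. Palladium-catalysed reductive syn-hydroarylation of 25 with F1 (Pd(OAc)2, PPh3, HCO2K, DMF, 60 °C) should place the aryl group on the alkyne carbon remote from silicon and hydrogen cis to it, giving the aryl vinylsilane with silicon cis to the chain F2. Iododesilylation with retention (N-iodosuccinimide, (CF3)2CHOH, 0 °C) gives the corresponding vinyl iodide F3. An intramolecular Nozaki–Hiyama–Kishi reaction (CrCl2, catalytic NiCl2, DMSO, rt) adds the alkenylchromium to the methyl ketone and gives the silicon-free 3-arylcyclohex-2-enol F4, which under the conditions of step 15 gives 29.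

2. Step 12. The existing γ-centre may epimerise through the dienamine of the enone, or catalyst and substrate may be mismatched so that facial selectivity is poor. The fallback makes the same carbon–carbon bond from the aryl side under neutral, non-enolising conditions; it sets out from 13 and 23 and comes back at 25. Hayashi–Miyaura conjugate addition of boronic acid 23 to enone 13 ([Rh(OH)(cod)]2, the BINAP enantiomer that delivers the (R) centre, dioxane/H2O, 40 °C) should give 25 directly with the MOM group already in place; no new compound arises (F0).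

3. Step 4. Base may enolise the carbon that bears the isopropenyl group, which racemises the only stereocentre or conjugates the alkene into the ring. The fallback avoids base on the ketone; it sets out from 6 and comes back at 7. Luche reduction (NaBH4, CeCl3·7H2O, MeOH, −78 °C) gives (6R)-3-methyl-6-(prop-1-en-2-yl)cyclohex-2-en-1-ol F5. Hydroxyl-directed epoxidation (VO(acac)2, t-BuOOH, CH2Cl2) gives (3R)-6-methyl-3-(prop-1-en-2-yl)-7-oxabicyclo[4.1.0]heptan-2-ol F6, and Dess–Martin periodinane (NaHCO3, CH2Cl2) oxidises it to 7.

**Further compounds**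

F1 | step 14 | 3-iodo-7,8-dimethoxy-4-(methoxymethoxy)-1-methylquinolin-2(1H)-one | COc1ccc2c(OCOC)c(I)c(=O)n(C)c2c1OC
F2 | step 14 | aryl vinylsilane from syn-hydroarylation of 25 (silicon cis to the chain) | C[Si](C)(C)/C=C(/c1c(OCOC)c2ccc(OC)c(OC)c2n(C)c1=O)\[C@@H](C(C)=C)[C@@H](CC(C)=O)c1c(OCOC)c2ccc(OC)c(OC)c2n(C)c1=O
F3 | step 14 | vinyl iodide from F2 (iodine cis to the chain) | I/C=C(/c1c(OCOC)c2ccc(OC)c(OC)c2n(C)c1=O)\[C@@H](C(C)=C)[C@@H](CC(C)=O)c1c(OCOC)c2ccc(OC)c(OC)c2n(C)c1=O
F4 | step 14 | (4R,5R)-3,5-bis[7,8-dimethoxy-4-(methoxymethoxy)-1-methyl-2-oxoquinolin-3-yl]-1-methyl-4-(prop-1-en-2-yl)cyclohex-2-en-1-ol | COc1ccc2c(OCOC)c(c(=O)n(C)c2c1OC)C1=CC(C)(O)C[C@@H](c3c(OCOC)c4ccc(OC)c(OC)c4n(C)c3=O)[C@@H]1C(C)=C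
F0 | step 12 | none | none
F5 | step 4 | (6R)-3-methyl-6-(prop-1-en-2-yl)cyclohex-2-en-1-ol | CC1=CC(O)[C@H](CC1)C(C)=C
F6 | step 4 | (3R)-6-methyl-3-(prop-1-en-2-yl)-7-oxabicyclo[4.1.0]heptan-2-ol | CC12OC1C(O)[C@H](CC2)C(C)=C
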